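The stirred vessel starts with electrophile and free base, and nucleophile runs in at a steady rate; the north flask is followed further, to the time asked.

the same everywhere: electrophile 0.050 M

| run | nucleophile | free base | remark | time |
|---|---|---|---|---|
| north | 0.045 M (fed, over 4.0 min) | 0.040 M | the very flask that is asked about, followed so far; the fed solution adds 0.25 times the starting volume |  |
| south-east | 0.068 M (fed, over 4.0 min) | 0.040 M | run made earlier; the fed solution adds 0.25 times the starting volume |  |
| flask | 0.0450 M (fed, over 4.0 min) | 0.0400 M | the fed solution adds 0.25 times the starting volume | 6.0 h |

- north (time / min: electrophile / %, target / %): 4.00: 57.6, 38.8; 10.0: 43.2, 44.3; 20.0: 36.5, 42.6; 30.0: 32.0, 41.8; 40.0: 28.3, 41.8; 50.0: 27.4, 42.7; 60.0: 25.2, 44.4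
- south-east (time / h: electrophile / %, target / %): 0.133: 25.9, 62.0; 0.333: 16.1, 55.2; 0.667: 9.6, 53.5; 1.00: 5.6, 54.0; 1.33: 3.2, 54.7; 2.00: 1.3, 56.6; 2.50: 0.1, 56.9

(readings scatter by 0.5 percentage points)

- part of the electrophile that has reacted at 6.0 h
- share of free nucleophile in free nucleophile and protonated nucleophile together, at 6.0 h

- amounts are per litre of the starting volume; all of the dose is in the solution fed
- a reading or a percentage of target counts all its forms, free or not
- the earlier runs do not show how much of nucleophile is bound; that part of a forecast is a guess

Take the main step first: one nucleophile turns over one electrophile. The number then comes from the charges: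

ceiling = 0.0450 M / 0.050 M = 90.0%

This ceiling, the nucleophile charge as a fraction of the electrophile charge, marks nucleophile as the limiting reagent of the north flask. In the south-east run the same ratio is 136%, and its electrophile came down to 0.1%.

Now add protonation. Protonated nucleophile waits unreacted, so the ceiling stays but is reached later. The north flask used 42.4% of its electrophile by 4.00 min, yet just 3.1 percentage points between 40.0 min and 60.0 min. As its measure for late times this reckoning takes the gap, the electrophile of the north flask still above its final level, which counts the unreacted nucleophile, whether free, protonated or bound: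

gap: 18.3% at 40.0 min, 15.2% at 60.0 min

first-order reading: ln(18.3% / 15.2%) / 20.0 min = 0.557 h⁻¹

gap at 6.0 h: 0.939%, so c = 89.1%

With a scatter of 0.5 points on each reading, this rate is rough.

Last come free base, taken here to share the proton, and the 30.4% of the charge absent from both columns of the north run at 60.0 min. Reckoned here as following target, they leave the ceiling unmoved. This reckoning gives no value for fr.

The forecast, a little below this reckoning, gives c = 88% (81% to 93%) and fr = 18% (6% to 42%), noting “The binding share is a guess.”

The north flask gives c = 90.0% and fr = 28.2%.

    acid set free → by-product carried off (k = 0.0366 min⁻¹)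
    electrophile + nucleophile → acid set free + target (k = 84.8 M⁻¹ min⁻¹)
    acid set free + free base ⇌ salt of the base (K = 38.0 M⁻¹, k = 58.4 M⁻¹ min⁻¹)
    nucleophile + target ⇌ idle adduct, settled at all times (K = 34.0 M⁻¹)
    nucleophile + acid set free ⇌ protonated nucleophile, settled at all times (K = 11000 M⁻¹)
    target ⇌ isomer of the product (K = 0.770, k = 0.0434 min⁻¹)

The north flask stands at its ceiling of 90.0% at 6.0 h, with 0% of its nucleophile charge left unbound then, and it still shows 90.0% at 60.0 h. The loss of acid set free to by-product carried off helps it get there by 6.0 h: without that step the flask reaches 84.3%, not 90.0%. For the neighbour with 0.011 M of nucleophile, the ceiling gives 22.0%; the computed flask gives 22.0%.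

The numbers in the tables are simulated for substances that don't exist.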